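## Structural features

The target is a 3,4-seco-abietane. A cyclohexanone ring B (C5 to C10) is fused through C8 and C9 to a hexasubstituted benzene ring C that carries hydroxyl groups on C11, C12 and C14 and an isopropyl group on C13. The C7 ketone is conjugated with ring C and hydrogen-bonded to the C14 hydroxyl, and C6 is its only enolisable position. C5 (H and the isopropenyl carbon C4) and the quaternary, benzylic C10 (methyl and the C1–C3 propanoic acid chain) are adjacent stereocentres, with C4 and C1 on one face of ring B and H-5 and the methyl on the other. The 1,2,4-trioxygenated arene oxidises in air to a hydroxyquinone, and the isopropenyl group next to a free acid can lactonise or isomerise under strong acid. The real difficulty is the tertiary/quaternary pair with its cis carbon appendages, together with an arene in which all six positions differ. The C5–C10 bond with its four substituents is the alkene of citraconic anhydride in disguise (two cis carbonyls for C4 and C1, plus H and CH3), and C6–C7(O)–C8–C9 is a 2-oxygenated butadiene; the key step exploits exactly this. The enone that the cycloaddition leaves exposes C8, its α-carbon, as the point where ring C can be attached.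

## Logic of the disconnections

31 back to 28 (through 30 and 29). No skeletal bond is cut. The two O–H bonds at C11 and C14, the C12–O bond to isopropyl and the oxidation level of C3 are adjusted. The reason is that the triol cannot survive an alcohol oxidation, whereas the quinone can. The gain is that all oxidative work is done on a stable compound. The demand is a last step that is a mild reduction under exclusion of air, and a hydrolysis at C12 that leaves the C7 ketone and the alkene alone.

28 back to 25 (through 27 and 26). The C9–C11 bond is cut and ring C is folded back into a four-membered ring attached through C14 to C8. The reason is that every substituent of ring C is then fixed by its position on the small ring. The gain is that the arene is reduced to a ring B alkene plus a cyclobutenone. The demand is a thermal ring opening that turns the alkenyl group inward and a closure onto C9 beside the quaternary centre. Protecting groups must be removed while ring C is still an electron-rich hydroquinone, because the C7 ketal is labile only then.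

25 back to 23, then to 19 and 20. The C13–isopropyl bond and the C8–C14 bond are cut. The reason is that 20 is symmetrical, so the first addition raises no regiochemical question, and the order of the two additions alone puts the isopropyl carbon next to the carbinol carbon. C8 is chosen because it is the α-carbon of the enone of 8 and is halogenated in one step, whereas C9 would need an oxygen transposition. The gain is that ring C comes from a purchased four-carbon unit. The demand is a C8 nucleophile with no carbonyl elsewhere, hence the C7 ketal and the C3 silyl ether in 19, and a second addition to a hindered carbonyl.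

19 back to 13 (through 18, 17, 16, 15 and 14). The C1–C2 bond is cut, the C4=C18 alkene is traced to a tertiary alcohol, and C3 is returned to the ester level. The reason is that C1 is already present at the acid level in 13 and reaches the aldehyde level as 14, to which two carbons are added at once. The gain is that the side chain and the isopropenyl group collapse into one lactone. The demand is a conjugate reduction that spares the vinyl bromide and a dehydration that runs toward a methyl group and not toward C5.

13 back to 8 (through 11 and 10). Both C4–CH3 bonds are cut, and the ketal and the bromine are removed. The reason is that the two anhydride carbonyls of 11 differ in their neighbours (tertiary C5 against quaternary C10), so a methyl nucleophile is steered to C4. The gain is the return to the cycloadduct. The demand is that the ketone be masked first, by a method that does not open the anhydride, and that bromination precede the masking because it needs the enone.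

8 back to 5 and 6. The C5–C6 and C9–C10 bonds are cut. The reason is that ring B, both stereocentres and the differentiated C1/C4 carbonyls then arise in one cycloaddition. The gain is two achiral-pool fragments and a recoverable auxiliary. The demand is regiocontrol (C6 to C5), endo control and facial control at the same time, and an unmasking that keeps the anhydride closed.

5 back to 3, then to 1 and 2. The O–Si bond and the C–N bond are cut. The reason is that the diene is the silyl enol ether of a vinylogous amide. The gain is two purchased compounds. The demand is kinetic enolisation at the methyl group.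

## Other disconnections considered

Alternative 1: The cut is at C10–C1 and C5–C4. In the forward sense the diene A2 would add to the C5=C10 alkene of the ortho-quinone A1 and give the cis-fused adduct A3, whose temporary ring A is later cleaved.
- In its favour: ring C arrives complete, so no late arene construction is needed. This is a point on which it is better than the chosen plan. Both stereocentres would be set in one step and the C7 oxygen is already there. The 1,2-dione could bind a chiral Lewis acid in a bidentate way, so catalytic enantiocontrol is conceivable where the chosen plan spends a stoichiometric auxiliary. This is a second point on which it is better.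
- Against it: the reacting carbon C10 of A1 carries a methyl group and sits next to the C11 methoxy group, and ortho-quinones can also react as heterodienes or at a carbonyl. The enol ether oxygen of A3 lies on C2, so cleavage at C2=C3 leaves an acetic acid chain on C10 (one carbon short) and a 1-formylethyl group on C5. A homologation, a three-step conversion into the isopropenyl group, removal of the C6 ketone and cleavage of three aryl methyl ethers beside an acid-sensitive alkene would follow.
- Comparison: on the origin of the cis relationship the two plans are equal, since both rely on suprafacial addition to a ring alkene. On step economy A3 would probably need as many steps as 8 does, and harsher ones at the end.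

Alternative 2: The cut is at C8–C14, and one step earlier at C9–C11. In the forward sense the 4-hydroxycyclobutenone A4, joined to ring B at C9, would open on heating and close onto C8 to give the hydroquinone A5.
- In its favour: the whole substitution pattern of ring C is decided by one addition to a pre-formed four-membered ring, and the advanced intermediate meets only one organometallic step. On this point it is better than the chosen plan, which needs two successive additions (steps 13 and 14). The ring expansion itself is the same reaction that the chosen plan uses in step 15, so on mechanism the two are equal.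
- Against it as the strategic step: it creates no stereocentre, so C5 and C10 must come from another reaction. It needs a metal at C9, the β-carbon of the ring B enone and the neighbour of the quaternary centre, which can only be reached by transposing oxygen over several steps. C7 would travel as a silyl ether and have to be re-oxidised beside a free hydroquinone. The isopropyl aryl ether of A5 would have to be cleaved with a boron halide in the presence of the isopropenyl group.
- Comparison: overall the preparation of A4 would be longer than that of 25.

Alternative 3: The cut is at C10–C5 and C7–C6. In the forward sense irradiation of the benzaldehyde A6 would give a hydroxy-ortho-quinodimethane that adds endo to the dihydropyranone A7 and forms A8.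
- In its favour: the fully oxygenated arene is carried in intact and ring B is closed with C5, C6, C7 and the quaternary C10 in one step. The lactone tie fixes the geometry of the dienol at C10. The extra carboxyl on C6 would leave as CO2 once C7 is a ketone, and the CH2O arm of A7 is a handle for the isopropenyl group. In convergence it is better than the chosen plan.
- Against it: the dienol terminus at C10 is fully substituted, so the cycloaddition would probably need templating by Ti(Oi-Pr)4. Absolute control would rest either on enantiopure A7, whose stereocentre is later erased, or on a chiral titanium complex. A6 is itself a hexasubstituted arene that costs a synthesis of its own. The end-game (oxidation at C7, decarboxylation, two lactone openings, a selenoxide elimination, two methyl ether cleavages) is no shorter than that of the chosen plan.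
- Comparison: the chosen plan is the more predictable in relative configuration, because the cis arrangement is locked in the dienophile. On total step count the two are about equal.

Key step: step 3

Remarks before the steps.
- The enantiomer of 2 used in step 1 is chosen so that the auxiliary of 5 steers 6, in the endo mode, to the diene face that leads to 8.
- Atom numbers are those of the abietane skeleton of 31: C1–C3 chain, C4 isopropenyl carbon, C5–C10 ring B, C11–C14 ring C, methyl on C10. From 8 onward C5 and C10 keep the arrangement of the target (H-5 and the C10 methyl on one face of ring B, C4 and C1 on the other). CIP letters change with the substituents and are quoted only for 8 and 31.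
- Check of structures: 8 is (3aR,7aS) and maps onto C5 and C10 of 31 without change, so no structure needed correction.
- Two points of design were tightened. The enone is unmasked with anhydrous acid, so that the anhydride stays closed and the released amine is protonated. Ring C is attached through C8 and not through C9.

## Steps

Step 1
Reactants: 1 (E)-4-methoxybut-3-en-2-one; 2 trans-2,5-diphenylpyrrolidine (of the handedness that delivers 8 in step 3)
Product: 3 (E)-4-(trans-2,5-diphenylpyrrolidin-1-yl)but-3-en-2-one
Conditions: THF, 50 °C
Reagents that add atoms: none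
Why: Addition–elimination of the secondary amine at the β-carbon of the β-methoxy enone (vinylogous transamidation); methanol is lost and the E vinylogous amide is the thermodynamic product.

Step 2
Reactants: 3 (E)-4-(trans-2,5-diphenylpyrrolidin-1-yl)but-3-en-2-one
Product: 5 (E)-3-(tert-butyldimethylsilyloxy)-1-(trans-2,5-diphenylpyrrolidin-1-yl)buta-1,3-diene, via potassium dienolate 4 (not isolated)
Conditions: KN(SiMe3)2, THF, −78 °C; TBSCl, −78 °C → rt
Reagents that add atoms: tert-butyl(chloro)dimethylsilane, CC(C)(C)[Si](C)(C)Cl
Why: Kinetic deprotonation of the methyl ketone gives the cross-conjugated dienolate, which is silylated on oxygen (silyl enol ether formation); the E enamine geometry is kept.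

Step 3
Reactants: 5 (E)-3-(tert-butyldimethylsilyloxy)-1-(trans-2,5-diphenylpyrrolidin-1-yl)buta-1,3-diene; 6 citraconic anhydride
Product: 8 (3aR,7aS)-7a-methyl-3a,4-dihydro-2-benzofuran-1,3,5(7aH)-trione, via cycloadduct 7 (not isolated)
Conditions: PhMe, −40 °C → rt; then HCl (2 M in Et2O), THF, −40 → 0 °C
Reagents that add atoms: none
Why: This is a normal-demand Diels–Alder reaction in which the amino and siloxy groups raise the diene HOMO, so the trisubstituted anhydride alkene should react without a Lewis acid; bond formation is concerted but asynchronous, C6–C5 leading and C9–C10 following. The closest known reaction type is the cycloaddition of 1-amino-3-siloxybutadienes carrying this C2-symmetric pyrrolidine with α-substituted acroleins and acrylates, and of citraconic anhydride with 1-alkoxy-3-siloxydienes. Ring B is closed by an intermolecular suprafacial–suprafacial [4+2] addition, both bonds being made in one transition state. The relative configuration of C5 and C10 (C4 and C1 cis, H-5 cis to the methyl) follows from suprafacial addition to the cis-locked dienophile, and their absolute configuration from the auxiliary, whose phenyl groups shield one diene face, combined with the endo placement of the anhydride. Because the aminated carbon C9 is flattened afterwards, endo/exo fidelity counts as much as facial fidelity, and the secondary-orbital preference of the anhydride and the exo preference of its methyl group point to the same transition state. The step needs the regiochemistry C6 to C5 and C9 to C10, which the large HOMO coefficient at the CH2 terminus and the higher electrophilicity and lower hindrance of the unsubstituted alkene carbon of 6 secure. Anhydrous HCl then cleaves the silyl enol ether and expels the protonated amine by β-elimination, giving the C7 enone with C8=C9 while the anhydride stays closed and the amine salt cannot acylate.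

Step 4
Reactants: 8 (3aR,7aS)-7a-methyl-3a,4-dihydro-2-benzofuran-1,3,5(7aH)-trione
Product: 10 6-bromo-7a-methyl-3a,4-dihydro-2-benzofuran-1,3,5(7aH)-trione (8 with Br on C8, ring fusion unchanged), via dibromide 9 (not isolated)
Conditions: Br2, CH2Cl2, 0 °C; then Et3N, 0 °C → rt
Reagents that add atoms: bromine, BrBr
Why: Addition of bromine to the enone alkene followed by E1cB loss of HBr (the C8 hydrogen is α to the ketone, bromide leaves from C9) is the standard route to 2-bromo enones; no stereocentre is touched and the anhydride is inert to both reagents.

Step 5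
Reactants: 10 6-bromo-7a-methyl-3a,4-dihydro-2-benzofuran-1,3,5(7aH)-trione
Product: 11 C7 ethylene ketal of 10 (1,3-dioxolane at C7, C8 bromide, C8=C9, cis-anhydride on C5/C10)
Conditions: Me3SiOCH2CH2OSiMe3, Me3SiOTf (cat.), CH2Cl2, −78 → −20 °C; pyridine quench
Reagents that add atoms: 1,2-bis(trimethylsilyloxy)ethane, C[Si](C)(C)OCCO[Si](C)(C)C
Why: Noyori ketalisation works by silyl transfer with no free alcohol or water present, so the ketone should be masked without opening the anhydride; the alkene cannot migrate because C10 is quaternary, and the product is the ketal of an α-keto vinyl anion equivalent.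

Step 6
Reactants: 11 C7 ethylene ketal of 10
Product: 13 cis-fused γ-lactone (ring O–C4(CH3)2–C5–C10–C1(=O); C7 dioxolane, C8 bromide, C8=C9), via hydroxy acid 12 (not isolated)
Conditions: MeMgBr (3 equiv), THF, −78 → 0 °C; then aq. citric acid, rt
Reagents that add atoms: methylmagnesium bromide, C[Mg]Br
Why: Grignard addition should occur twice at the C4 carbonyl, the less hindered of the two anhydride carbonyls (tertiary C5 against quaternary C10), by way of the keto carboxylate; mild acid then lactonises the tertiary hydroxy acid. The ketone intermediate is consumed faster than it enolises, so C5 is not epimerised.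

Step 7
Reactants: 13 cis-fused γ-lactone
Product: 14 lactol of 13 (C1 hemiacetal, either anomer)
Conditions: i-Bu2AlH (1.2 equiv), CH2Cl2, −78 °C; aq. potassium sodium tartrate
Reagents that add atoms: none
Why: Partial reduction of a lactone by i-Bu2AlH at low temperature stops at the aluminium hemiacetal, which gives the lactol on work-up; the ketal and the vinyl bromide are inert.

Step 8
Reactants: 14 lactol of 13
Product: 15 ethyl (E)-enoate (C10 bears CH=CH–CO2Et, C5 bears C(CH3)2OH; C7 dioxolane, C8 bromide)
Conditions: Ph3P=CHCO2Et, PhMe, 90 °C
Reagents that add atoms: ethyl (triphenylphosphoranylidene)acetate, CCOC(=O)C=P(c1ccccc1)(c1ccccc1)c1ccccc1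
Why: Wittig olefination of the open hydroxy-aldehyde form of the lactol with a stabilised ylide gives the E enoate and adds C2 and C3; the neutral medium keeps the tertiary hydroxyl from adding back to the enoate.

Step 9
Reactants: 15 ethyl (E)-enoate
Product: 16 saturated ethyl ester (C10 bears CH2CH2CO2Et, C5 bears C(CH3)2OH; C7 dioxolane, C8 bromide)
Conditions: [(Ph3P)CuH]6 (cat.), PhMe2SiH, t-BuOH, PhMe, rt
Reagents that add atoms: none
Why: Copper hydride 1,4-reduction is selective for the conjugated ester; the vinyl bromide, the ketal and the tertiary alcohol are not affected, and t-BuOH protonates the copper enolate.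

Step 10
Reactants: 16 saturated ethyl ester
Product: 17 isopropenyl ester (C10 bears CH2CH2CO2Et, C5 bears C(CH3)=CH2; C7 dioxolane, C8 bromide)
Conditions: SOCl2, pyridine, CH2Cl2, −20 → 0 °C
Reagents that add atoms: none
Why: Dehydration of the tertiary alcohol through its chlorosulfite by E2 elimination; loss of a methyl hydrogen gives the isopropenyl group, while the tetrasubstituted alkene toward C5 is disfavoured by allylic 1,3-strain against the quaternary C10, so C5 keeps its configuration.

Step 11
Reactants: 17 isopropenyl ester
Product: 18 primary alcohol (C10 bears (CH2)3OH, C5 isopropenyl; C7 dioxolane, C8 bromide)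
Conditions: i-Bu2AlH (2.5 equiv), CH2Cl2, −78 → 0 °C; aq. potassium sodium tartrate
Reagents that add atoms: none
Why: i-Bu2AlH reduces the ester to the primary alcohol by two hydride transfers without touching the vinyl bromide or either alkene.

Step 12
Reactants: 18 primary alcohol
Product: 19 TBS ether of 18 (C10 bears (CH2)3OSi(t-Bu)Me2)
Conditions: TBSCl, imidazole, DMF, rt
Reagents that add atoms: tert-butyl(chloro)dimethylsilane, CC(C)(C)[Si](C)(C)Cl
Why: Standard silylation of a primary alcohol; the silyl ether carries C3 through the organolithium steps.

Step 13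
Reactants: 19 TBS ether of 18; 20 diisopropyl squarate
Product: 23 4-(C8-alkenyl)-2,3-di(propan-2-yloxy)-4-(trimethylsilyloxy)cyclobut-2-en-1-one (C8-alkenyl = ring B of 19 joined at C8), via vinyllithium 21 (not isolated), via lithium alkoxide 22 (not isolated)
Conditions: t-BuLi (2.1 equiv), THF, −78 °C; 20, −78 °C; Me3SiCl, −78 → 0 °C
Reagents that add atoms: chlorotrimethylsilane, C[Si](C)(C)Cl
Why: Bromine–lithium exchange gives the 2-lithio enone ketal (β-elimination of the ketal oxygen is impossible within the ring), which adds 1,2 to one of the two equivalent carbonyls of the squarate; silylation blocks the new alkoxide. The carbinol centre forms without control and is lost again in step 15.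

Step 14
Reactants: 23 4-(C8-alkenyl)-2,3-di(propan-2-yloxy)-4-(trimethylsilyloxy)cyclobut-2-en-1-one
Product: 25 4-(C8-alkenyl)-3-(propan-2-yl)-2-(propan-2-yloxy)-4-(trimethylsilyloxy)cyclobut-2-en-1-one, via lithium alkoxide 24 (not isolated)
Conditions: i-PrLi, THF, −78 °C; (CF3CO)2O, −78 → 0 °C; aq. NaHCO3
Reagents that add atoms: isopropyllithium, [Li]C(C)C
Why: 1,2-Addition of i-PrLi to the remaining carbonyl is followed by trifluoroacetylation of the new alkoxide, ionisation assisted by the enol ether and hydrolysis of the oxocarbenium ion with loss of propan-2-ol (the acid-triggered carbonyl transposition of squarate adducts). This order of additions places the isopropyl carbon next to the silyloxy carbinol carbon, as C13 next to C14 requires.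

Step 15
Reactants: 25 4-(C8-alkenyl)-3-(propan-2-yl)-2-(propan-2-yloxy)-4-(trimethylsilyloxy)cyclobut-2-en-1-one
Product: 28 11,14-quinone keto alcohol (C12 O-i-Pr, C13 i-Pr, C7 ketone, C10 bears (CH2)3OH, C5 isopropenyl), via silyl hydroquinone 26 (not isolated), via hydroquinone 27 (not isolated)
Conditions: PhMe, 110 °C; then 1 M HCl, THF, rt, argon; then FeCl3, H2O, 0 °C
Reagents that add atoms: water, O
Why: Moore rearrangement: thermal conrotatory opening of the cyclobutenone (silyloxy outward, alkenyl inward) gives a dienylketene whose ketene carbon C11 closes onto C9 by a six-electron electrocyclisation, and tautomerisation gives the arene. Aqueous acid then removes the aryl silyl ether, the benzylic dioxolane (labile while the ring is electron-rich) and the primary silyl ether. FeCl3 oxidises the hydroquinone to the quinone, the form in which ring C tolerates the next oxidation.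

Step 16
Reactants: 28 11,14-quinone keto alcohol
Product: 29 quinone keto acid (28 with C3 as CO2H)
Conditions: TEMPO (cat.), PhI(OAc)2, MeCN/H2O, rt
Reagents that add atoms: water, O
Why: Nitroxyl-catalysed oxidation with PhI(OAc)2 in aqueous acetonitrile takes a primary alcohol to the carboxylic acid; the quinone, the ketone and the isopropenyl group are inert.

Step 17
Reactants: 29 quinone keto acid
Product: 30 12-hydroxy-11,14-quinone keto acid (29 with OH in place of O-i-Pr)
Conditions: LiOH, THF/H2O, 0 °C → rt; then 1 M HCl to pH 3
Reagents that add atoms: lithium hydroxide, [Li+].[OH-]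
Why: The isopropoxy quinone is a vinylogous ester; hydroxide adds at C12 and expels isopropoxide (addition–elimination), and acidification returns the hydroxyquinone and the free acid.

Step 18
Reactants: 30 12-hydroxy-11,14-quinone keto acid
Product: 31 3-[(1R,2S)-5,7,8-trihydroxy-1-methyl-4-oxo-6-(propan-2-yl)-2-(prop-1-en-2-yl)-1,2,3,4-tetrahydronaphthalen-1-yl]propanoic acid (target)
Conditions: Na2S2O4, EtOAc/H2O (degassed), rt, argon
Reagents that add atoms: none
Why: Two-electron reduction of the quinone by dithionite gives the 11,12,14-triol; nothing else in the molecule is reducible under these conditions, and the product is kept under argon.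

## Compound list

1 | (E)-4-methoxybut-3-en-2-one | CO/C=C/C(C)=O | starting material
2 | trans-2,5-diphenylpyrrolidine (one enantiomer; hand of the auxiliary not drawn here or in 3, 4, 5 and 7) | N1C(c2ccccc2)CCC1c1ccccc1 | starting material
3 | (E)-4-(trans-2,5-diphenylpyrrolidin-1-yl)but-3-en-2-one | CC(=O)/C=C/N1C(c2ccccc2)CCC1c1ccccc1 | intermediate
4 | potassium (3E)-4-(trans-2,5-diphenylpyrrolidin-1-yl)buta-1,3-dien-2-olate | [K+].[O-]C(=C)/C=C/N1C(c2ccccc2)CCC1c1ccccc1 | intermediate (not isolated)
5 | (E)-3-(tert-butyldimethylsilyloxy)-1-(trans-2,5-diphenylpyrrolidin-1-yl)buta-1,3-diene | C=C(O[Si](C)(C)C(C)(C)C)/C=C/N1C(c2ccccc2)CCC1c1ccccc1 | intermediate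
6 | citraconic anhydride (3-methylfuran-2,5-dione) | CC1=CC(=O)OC1=O | starting material
7 | endo cycloadduct, 6-(tert-butyldimethylsilyloxy)-4-(trans-2,5-diphenylpyrrolidin-1-yl)-3a-methyl-3a,4,7,7a-tetrahydro-2-benzofuran-1,3-dione (amine on C9 cis to the anhydride; C5 and C10 as in 8) | CC(C)(C)[Si](C)(C)OC1=C[C@H](N2C(c3ccccc3)CCC2c2ccccc2)[C@]4(C)C(=O)OC(=O)[C@@H]4C1 | intermediate (not isolated)
8 | (3aR,7aS)-7a-methyl-3a,4-dihydro-2-benzofuran-1,3,5(7aH)-trione | O=C1[C@@H]2CC(=O)C=C[C@]2(C)C(=O)O1 | intermediate
9 | trans-6,7-dibromo-7a-methyltetrahydro-2-benzofuran-1,3,5-trione (bromine on C8 and C9 of 8) | O=C1[C@@H]2CC(=O)C(Br)C(Br)[C@]2(C)C(=O)O1 | intermediate (not isolated)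
10 | 6-bromo-7a-methyl-3a,4-dihydro-2-benzofuran-1,3,5(7aH)-trione (8 with Br on C8, ring fusion unchanged) | O=C1[C@@H]2CC(=O)C(Br)=C[C@]2(C)C(=O)O1 | intermediate
11 | C7 ethylene ketal of 10 (1,3-dioxolane at C7, C8 bromide, C8=C9, cis-anhydride on C5/C10) | O=C1[C@@H]2CC3(OCCO3)C(Br)=C[C@]2(C)C(=O)O1 | intermediate
12 | hydroxy acid (C5 bears C(CH3)2OH, C10 bears CO2H and CH3, the two groups cis; C7 dioxolane, C8 bromide) | CC(C)(O)[C@@H]1CC2(OCCO2)C(Br)=C[C@]1(C)C(=O)O | intermediate (not isolated)
13 | cis-fused γ-lactone (ring O–C4(CH3)2–C5–C10–C1(=O); C7 dioxolane, C8 bromide, C8=C9) | CC1(C)[C@@H]2CC3(OCCO3)C(Br)=C[C@]2(C)C(=O)O1 | intermediate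
14 | lactol of 13 (C1 hemiacetal, either anomer) | CC1(C)[C@@H]2CC3(OCCO3)C(Br)=C[C@]2(C)C(O)O1 | intermediate
15 | ethyl (E)-enoate (C10 bears CH=CH–CO2Et, C5 bears C(CH3)2OH; C7 dioxolane, C8 bromide) | CCOC(=O)/C=C/[C@@]1(C)C=C(Br)C2(OCCO2)C[C@H]1C(C)(C)O | intermediate
16 | saturated ethyl ester (C10 bears CH2CH2CO2Et, C5 bears C(CH3)2OH; C7 dioxolane, C8 bromide) | CCOC(=O)CC[C@@]1(C)C=C(Br)C2(OCCO2)C[C@H]1C(C)(C)O | intermediate
17 | isopropenyl ester (C10 bears CH2CH2CO2Et, C5 bears C(CH3)=CH2; C7 dioxolane, C8 bromide) | CCOC(=O)CC[C@@]1(C)C=C(Br)C2(OCCO2)C[C@H]1C(C)=C | intermediate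
18 | primary alcohol (C10 bears (CH2)3OH, C5 isopropenyl; C7 dioxolane, C8 bromide) | OCCC[C@@]1(C)C=C(Br)C2(OCCO2)C[C@H]1C(C)=C | intermediate
19 | TBS ether of 18 (C10 bears (CH2)3OSi(t-Bu)Me2) | CC(C)(C)[Si](C)(C)OCCC[C@@]1(C)C=C(Br)C2(OCCO2)C[C@H]1C(C)=C | intermediate
20 | diisopropyl squarate, 3,4-di(propan-2-yloxy)cyclobut-3-ene-1,2-dione | CC(C)OC1=C(OC(C)C)C(=O)C1=O | starting material
21 | C8 vinyllithium from 19 (Li in place of Br) | CC(C)(C)[Si](C)(C)OCCC[C@@]1(C)C=C([Li])C2(OCCO2)C[C@H]1C(C)=C | intermediate (not isolated)
22 | lithium 4-(C8-alkenyl)-2,3-di(propan-2-yloxy)-1-oxocyclobut-2-en-4-olate | [Li+].CC(C)OC1=C(OC(C)C)C([O-])(C2=C[C@](C)(CCCO[Si](C)(C)C(C)(C)C)[C@H](C(C)=C)CC23OCCO3)C1=O | intermediate (not isolated)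
23 | 4-(C8-alkenyl)-2,3-di(propan-2-yloxy)-4-(trimethylsilyloxy)cyclobut-2-en-1-one | CC(C)OC1=C(OC(C)C)C(O[Si](C)(C)C)(C2=C[C@](C)(CCCO[Si](C)(C)C(C)(C)C)[C@H](C(C)=C)CC23OCCO3)C1=O | intermediate
24 | lithium 4-(C8-alkenyl)-1-(propan-2-yl)-2,3-di(propan-2-yloxy)-4-(trimethylsilyloxy)cyclobut-2-en-1-olate | [Li+].CC(C)OC1=C(OC(C)C)C(O[Si](C)(C)C)(C2=C[C@](C)(CCCO[Si](C)(C)C(C)(C)C)[C@H](C(C)=C)CC23OCCO3)C1([O-])C(C)C | intermediate (not isolated)
25 | 4-(C8-alkenyl)-3-(propan-2-yl)-2-(propan-2-yloxy)-4-(trimethylsilyloxy)cyclobut-2-en-1-one | CC(C)OC1=C(C(C)C)C(O[Si](C)(C)C)(C2=C[C@](C)(CCCO[Si](C)(C)C(C)(C)C)[C@H](C(C)=C)CC23OCCO3)C1=O | intermediate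
26 | ring C hydroquinone mono(trimethylsilyl) ether (C11 OH, C12 O-i-Pr, C13 i-Pr, C14 OSiMe3; C7 dioxolane; C10 bears (CH2)3OTBS; C5 isopropenyl) | C=C(C)[C@@H]1CC3(OCCO3)c2c(O[Si](C)(C)C)c(C(C)C)c(OC(C)C)c(O)c2[C@]1(C)CCCO[Si](C)(C)C(C)(C)C | intermediate (not isolated)
27 | hydroquinone keto alcohol (C11 OH, C12 O-i-Pr, C13 i-Pr, C14 OH, C7 ketone, C10 bears (CH2)3OH, C5 isopropenyl) | C=C(C)[C@@H]1CC(=O)c2c(O)c(C(C)C)c(OC(C)C)c(O)c2[C@]1(C)CCCO | intermediate (not isolated)
28 | 11,14-quinone keto alcohol (quinone of 27) | C=C(C)[C@@H]1CC(=O)C2=C([C@]1(C)CCCO)C(=O)C(OC(C)C)=C(C(C)C)C2=O | intermediate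
29 | quinone keto acid (28 with C3 as CO2H) | C=C(C)[C@@H]1CC(=O)C2=C([C@]1(C)CCC(=O)O)C(=O)C(OC(C)C)=C(C(C)C)C2=O | intermediate
30 | 12-hydroxy-11,14-quinone keto acid | C=C(C)[C@@H]1CC(=O)C2=C([C@]1(C)CCC(=O)O)C(=O)C(O)=C(C(C)C)C2=O | intermediate
31 | 3-[(1R,2S)-5,7,8-trihydroxy-1-methyl-4-oxo-6-(propan-2-yl)-2-(prop-1-en-2-yl)-1,2,3,4-tetrahydronaphthalen-1-yl]propanoic acid | C=C(C)[C@@H]1CC(=O)c2c(O)c(C(C)C)c(O)c(O)c2[C@]1(C)CCC(=O)O | target

## Step count and least certain steps

Total: 18 steps. Longest linear sequence: 18 steps (1 to 31); 2, 6 and 20 enter as purchased.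

Step 3 (key step). The most likely failure is incomplete discrimination of the two diene faces by the auxiliary, or leakage through the exo transition state. Since C9 is flattened afterwards, either would erode the enantiomeric purity of 8. Partial opening of the anhydride during unmasking is the second concern. Fallback, from 6 back to 8: 6 is combined under the conditions of step 3 with the achiral 1-(dimethylamino)-3-(tert-butyldimethylsilyloxy)buta-1,3-diene F1. The racemic endo cycloadduct F2 is unmasked with HCl to the racemate of 8, that is 8 together with its (3aS,7aR) antipode F3. The enantiomers are separated by preparative chromatography on a polysaccharide chiral stationary phase with an alcohol-free eluent, and 8 re-enters at step 4.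

Step 5. The silyl triflate may activate the anhydride toward acylative opening by the bis-silyl glycol, and ketalisation of the hindered, electron-poor bromo enone may be slow. Fallback, from 10 back to 13: 10 is opened with methanol at the less hindered C4 carbonyl to the half ester F4 (methyl ester on C5, acid on C10). Me3SiCHN2 gives the dimethyl ester F5. Ethylene glycol and TsOH in benzene with removal of water give the C7 ketal diester F6. MeMgBr (3 equiv) adds twice to the less hindered ester on C5, and the tertiary alkoxide closes onto the C10 ester to give 13.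

Step 8. The open hydroxy aldehyde is a minor tautomer and its formyl carbon is neopentyl, so olefination may be slow. Conjugate addition of the tertiary hydroxyl to the new enoate could also close a tetrahydrofuran. Fallback, from 13 back to 17, with dehydration before olefination so that no hydroxyl is present and the aldehyde is free:
- excess i-Bu2AlH reduces 13 to the diol F7;
- Ac2O and pyridine acetylate only the primary hydroxyl, giving the acetate F8;
- SOCl2 and pyridine dehydrate the tertiary alcohol to the isopropenyl acetate F9;
- K2CO3 in methanol frees the neopentyl alcohol F10;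
- Dess–Martin periodinane gives the aldehyde F11;
- (EtO)2P(O)CH2CO2Et and NaH give the E enoate F12;
- the copper hydride reduction of step 9 gives 17.

Step 14. The carbonyl of 23 is flanked by a fully substituted carbon, so i-PrLi may transfer a β-hydride or act as a base instead of adding. The anhydride-triggered rearrangement could also ionise on the wrong side. Fallback, from 20 and 21 (made from 19 as in step 13) back to 27, with the regiochemistry set on the small ring before the coupling:
- 20 with i-PrLi and then (CF3CO)2O gives 3-(propan-2-yl)-4-(propan-2-yloxy)cyclobut-3-ene-1,2-dione F13;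
- Noyori ketalisation masks its more electrophilic carbonyl, the one flanking the isopropoxy carbon, as the monoketal F14;
- 21 adds to the only free carbonyl to give the tertiary alcohol F15;
- dilute aqueous acid hydrolyses the four-ring ketal to the 4-hydroxycyclobutenone F16;
- heating in toluene gives the hydroquinone F17;
- the acid treatment of step 15 converts F17 into 27, which is oxidised to 28 as before.

## Further compounds

F1 | step 3 | 1-(dimethylamino)-3-(tert-butyldimethylsilyloxy)buta-1,3-diene | C=C(O[Si](C)(C)C(C)(C)C)/C=C/N(C)C
F2 | step 3 | racemic endo cycloadduct, 6-(tert-butyldimethylsilyloxy)-4-(dimethylamino)-3a-methyl-3a,4,7,7a-tetrahydro-2-benzofuran-1,3-dione (one enantiomer drawn) | CC(C)(C)[Si](C)(C)OC1=C[C@H](N(C)C)[C@]2(C)C(=O)OC(=O)[C@@H]2C1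
F3 | step 3 | (3aS,7aR)-7a-methyl-3a,4-dihydro-2-benzofuran-1,3,5(7aH)-trione, antipode of 8 | O=C1[C@H]2CC(=O)C=C[C@@]2(C)C(=O)O1
F4 | step 5 | half ester of 10 (CO2CH3 on C5, CO2H on C10, C7 ketone, C8 bromide) | COC(=O)[C@@H]1CC(=O)C(Br)=C[C@]1(C)C(=O)O
F5 | step 5 | dimethyl ester of F4 | COC(=O)[C@@H]1CC(=O)C(Br)=C[C@]1(C)C(=O)OC
F6 | step 5 | C7 ethylene ketal of F5 | COC(=O)[C@@H]1CC2(OCCO2)C(Br)=C[C@]1(C)C(=O)OC
F7 | step 8 | diol (C5 bears C(CH3)2OH, C10 bears CH2OH; C7 dioxolane, C8 bromide) | CC(C)(O)[C@@H]1CC2(OCCO2)C(Br)=C[C@]1(C)CO
F8 | step 8 | primary acetate of F7 | CC(C)(O)[C@@H]1CC2(OCCO2)C(Br)=C[C@]1(C)COC(C)=O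
F9 | step 8 | isopropenyl acetate (C5 bears C(CH3)=CH2, C10 bears CH2OAc) | C=C(C)[C@@H]1CC2(OCCO2)C(Br)=C[C@]1(C)COC(C)=O
F10 | step 8 | isopropenyl alcohol (C10 bears CH2OH) | C=C(C)[C@@H]1CC2(OCCO2)C(Br)=C[C@]1(C)CO
F11 | step 8 | isopropenyl aldehyde (C10 bears CHO) | C=C(C)[C@@H]1CC2(OCCO2)C(Br)=C[C@]1(C)C=O
F12 | step 8 | ethyl (E)-enoate with isopropenyl group (C10 bears CH=CH–CO2Et) | C=C(C)[C@@H]1CC2(OCCO2)C(Br)=C[C@]1(C)/C=C/C(=O)OCC
F13 | step 14 | 3-(propan-2-yl)-4-(propan-2-yloxy)cyclobut-3-ene-1,2-dione | CC(C)OC1=C(C(C)C)C(=O)C1=O
F14 | step 14 | 2-(propan-2-yl)-3-(propan-2-yloxy)-5,8-dioxaspiro[3.4]oct-2-en-1-one | CC(C)OC1=C(C(C)C)C(=O)C12OCCO2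
F15 | step 14 | 1-(C8-alkenyl)-1-hydroxy adduct of F14 (C8-alkenyl as in 23) | CC(C)OC1=C(C(C)C)C(O)(C3=C[C@](C)(CCCO[Si](C)(C)C(C)(C)C)[C@H](C(C)=C)CC34OCCO4)C12OCCO2
F16 | step 14 | 4-(C8-alkenyl)-4-hydroxy-3-(propan-2-yl)-2-(propan-2-yloxy)cyclobut-2-en-1-one | CC(C)OC1=C(C(C)C)C(O)(C3=C[C@](C)(CCCO[Si](C)(C)C(C)(C)C)[C@H](C(C)=C)CC34OCCO4)C1=O
F17 | step 14 | ring C hydroquinone (C11 OH, C12 O-i-Pr, C13 i-Pr, C14 OH; C7 dioxolane; C10 bears (CH2)3OTBS) | C=C(C)[C@@H]1CC3(OCCO3)c2c(O)c(C(C)C)c(OC(C)C)c(O)c2[C@]1(C)CCCO[Si](C)(C)C(C)(C)C
A1 | alternative 1 | 5,6,8-trimethoxy-4-methyl-7-(propan-2-yl)naphthalene-1,2-dione | CC1=CC(=O)C(=O)c2c(OC)c(C(C)C)c(OC)c(OC)c12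
A2 | alternative 1 | (3E)-2-(tert-butyldimethylsilyloxy)penta-1,3-diene | C=C(O[Si](C)(C)C(C)(C)C)/C=C/C
A3 | alternative 1 | cis-fused cycloadduct with C10 methyl, silyl enol ether in the temporary ring and C6,C7-dione | C1C(O[Si](C)(C)C(C)(C)C)=C[C@H](C)[C@@H]2C(=O)C(=O)c3c(OC)c(C(C)C)c(OC)c(OC)c3[C@]12C
A4 | alternative 2 | 4-hydroxy-2-(propan-2-yl)-3-(propan-2-yloxy)cyclobut-2-en-1-one carrying at C4 the ring B alkenyl joined at C9 (C7 OTBS, C5 isopropenyl, C10 methyl and (CH2)3OTBS) | C=C(C)[C@@H]1C[C@@H](O[Si](C)(C)C(C)(C)C)C=C(C2(O)C(=O)C(C(C)C)=C2OC(C)C)[C@]1(C)CCCO[Si](C)(C)C(C)(C)C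
A5 | alternative 2 | ring B/C hydroquinone with C12 isopropyl ether, C7 silyl ether and silyloxypropyl chain | C=C(C)[C@@H]1C[C@@H](O[Si](C)(C)C(C)(C)C)c2c(O)c(C(C)C)c(OC(C)C)c(O)c2[C@]1(C)CCCO[Si](C)(C)C(C)(C)C
A6 | alternative 3 | 7,9-dimethoxy-5-methyl-2-oxo-8-(propan-2-yl)-2,3,4,5-tetrahydro-1-benzoxepine-6-carbaldehyde | O=Cc1c(OC)c(C(C)C)c(OC)c2OC(=O)CCC(C)c12
A7 | alternative 3 | (5R)-5-methyl-5,6-dihydro-2H-pyran-2-one | O=C1C=C[C@@H](C)CO1
A8 | alternative 3 | ring B carbinol with cis-fused δ-lactone on C5/C6 and aryl lactone on C10 | O=C3OC[C@H](C)[C@@H]1[C@H]3[C@H](O)c2c(OC)c(C(C)C)c(OC)c4OC(=O)CC[C@@]1(C)c24
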